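Retrosynthesis (labdane numbering: C17 on C8, C11–C12 the arm on C9, C13–C16 the imide carbons): C12=C13 is cut first (Wittig, the imide ring arrives intact), then C7–O and C2–Cl (late functionalisation), C8=C17 (methylenation of a C8 ketone), C9–C10 (radical ring closure) and C9=C11 (aldol condensation).
What makes the ring closure possible: ring A of α-ionone already holds the trisubstituted C1=C10 alkene next to C5, and the C5 chain C6–C7–C8 places an enoate β-carbon (C9) where a C10 radical closes ring B.
Forward order: ring A is bought; the ionone methyl ketone (C8, its methyl = C9) is extended by C11–C12; ring B closes in step 5; Cl, C17, the C7 oxygen and, last, the succinimide follow.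
C8 is a dioxolane during the closure: a C8 methylene would give a cross-conjugated dienoate that should take up the hydrogen atom faster than the ring alkene, and a free ketone would direct the radical to C11.
Stereochemistry: C5 from (S)-α-ionone; C10 and C9 from the chair-like closure anti to the axial C4 methyl (C9 is also equilibrated next to the C8 ketone); C2 by chlorine transfer to the open α face; C7 by axial hydride addition to the 7-ketone; the E alkene from the stabilised ylide.
Key step: step 5

Assumption: (S)-α-ionone is bought in enantiomerically enriched form (it is offered as a resolved aroma chemical); ethyl esters are used throughout so that the ethanol solvent of step 5 cannot scramble the ester.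

Step 1
Reactants: 1 (S)-α-ionone
Product: 2 (S)-7,8-dihydro-α-ionone, 4-[(1S)-2,6,6-trimethylcyclohex-2-en-1-yl]butan-2-one
Conditions: [(Ph3P)CuH]6 (cat.), PhMe2SiH, t-BuOH, toluene, rt
Reagents that add atoms: none
Why: Stryker-type copper hydride conjugate reduction delivers hydride only to the enone β-carbon (C6); the isolated ring alkene is not a substrate and the non-basic conditions leave C5 untouched.

Step 2
Reactants: 2 (S)-7,8-dihydro-α-ionone; 3 ethyl glyoxylate
Product: 5 ethyl 2-hydroxy-4-oxo-6-[(1S)-2,6,6-trimethylcyclohex-2-en-1-yl]hexanoate (both C2 epimers), via lithium enolate 4 (not isolated)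
Conditions: LDA, THF, −78 °C; then 3; then AcOH
Reagents that add atoms: none
Why: Kinetic deprotonation occurs at the methyl group of the methyl ketone, and the enolate undergoes a crossed aldol addition to the non-enolisable glyoxylate aldehyde; the carbinol centre forms without control and is removed in step 3.

Step 3
Reactants: 5 ethyl 2-hydroxy-4-oxo-6-[(1S)-2,6,6-trimethylcyclohex-2-en-1-yl]hexanoate
Product: 7 ethyl (E)-4-oxo-6-[(1S)-2,6,6-trimethylcyclohex-2-en-1-yl]hex-2-enoate, via mesylate 6 (not isolated)
Conditions: MsCl, Et3N, CH2Cl2, 0 °C → rt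
Reagents that add atoms: none
Why: Mesylation and E1cB elimination through the ketone enolate complete the aldol condensation and should give the conjugated 4-oxo-2-enoate as its favoured E isomer.

Step 4
Reactants: 7 ethyl (E)-4-oxo-6-[(1S)-2,6,6-trimethylcyclohex-2-en-1-yl]hex-2-enoate
Product: 8 ethyl (E)-3-{2-[2-((1S)-2,6,6-trimethylcyclohex-2-en-1-yl)ethyl]-1,3-dioxolan-2-yl}prop-2-enoate
Conditions: (TMSOCH2)2, TMSOTf (cat.), CH2Cl2, −78 → −20 °C
Reagents that add atoms: 1,2-bis(trimethylsilyloxy)ethane, C[Si](C)(C)OCCO[Si](C)(C)C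
Why: Noyori ketalisation converts conjugated ketones into dioxolanes at low temperature without strong protic acid, so the ring alkene and C5 should survive; the ketal removes the ketone's pull on C11 and leaves the ester as the only activating group.

Step 5
Reactants: 8 ethyl (E)-3-{2-[2-((1S)-2,6,6-trimethylcyclohex-2-en-1-yl)ethyl]-1,3-dioxolan-2-yl}prop-2-enoate
Product: 9 ethyl 8,8-(ethylenedioxy)-13,14,15,16,17-pentanorlabdan-12-oate (trans-decalin, 5α-H, 10β-CH3, 9α-H, CH2CO2Et arm 9β equatorial, C8 spiro-dioxolane)
Conditions: Fe(acac)3 (30 mol%), PhSiH3, EtOH/(CH2OH)2 (5:1), 60 °C, high dilution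
Reagents that add atoms: none
Why: An iron hydride formed from Fe(acac)3 and PhSiH3 transfers a hydrogen atom to C1 of the C1=C10 alkene (Markovnikov), the nucleophilic tertiary C10 radical adds to the enoate β-carbon C9, and the α-ester radical at C11 is reduced and protonated by the alcohol solvent. The closest known reaction type is the MHAT-initiated reductive olefin–enoate coupling (radical conjugate addition, Giese type) used to build quaternary centres, here in its intramolecular form. Ring B (C5–C6–C7–C8–C9–C10) closes 6-exo-trig. C10 is controlled by C5 and the axial C4 methyl: the lobe of the radical syn to that methyl is shielded, so C9 bonds to the other lobe with the tether equatorial on ring A and the fusion becomes trans, as in stepwise radical polyene cyclisations that pass through the same C10 radical; C9 is controlled by the chair transition state with the (E)-enoate arm pseudo-equatorial, which gives the 9β arm. The step needs hydrogen-atom transfer to the ring alkene only and attack at C9 only, and the substrate secures both because it holds no diene or second electron-rich alkene (C8 is a ketal, not a methylene) and because the ester is the sole group polarising the C9=C11 bond.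

Step 6
Reactants: 9 ethyl 8,8-(ethylenedioxy)-13,14,15,16,17-pentanorlabdan-12-oate
Product: 10 ethyl 8-oxo-13,14,15,16,17-pentanorlabdan-12-oate (configuration as in 9)
Conditions: 2 M HCl, THF, 40 °C
Reagents that add atoms: water, O
Why: Acid-catalysed ketal hydrolysis unmasks the C8 ketone, and under the same enolising conditions C9, now α to the ketone, should settle in the equatorial 9β configuration.

Step 7
Reactants: 10 ethyl 8-oxo-13,14,15,16,17-pentanorlabdan-12-oate
Product: 11 ethyl 2α-chloro-8-oxo-13,14,15,16,17-pentanorlabdan-12-oate (equatorial Cl)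
Conditions: ArC(O)N(Cl)t-Bu (Ar = 3,5-(CF3)2C6H3), Cs2CO3, PhH, visible light, 55 °C
Reagents that add atoms: N-chloro-N-tert-butyl-3,5-bis(trifluoromethyl)benzamide, CC(C)(C)N(Cl)C(=O)c1cc(cc(c1)C(F)(F)F)C(F)(F)F
Why: Radical C–H chlorination by a bulky amidyl radical is known to select the C2 methylene of sclareolide-type 4,4,10-trimethyl-trans-decalins; here C1 and C3 are neopentyl, C6, C7, C9 and C11 are deactivated by the ketone and ester, and chlorine should reach the C2 radical from the α face, away from the two syn-axial methyl groups.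

Step 8
Reactants: 11 ethyl 2α-chloro-8-oxo-13,14,15,16,17-pentanorlabdan-12-oate
Product: 12 ethyl 2α-chloro-13,14,15,16-tetranorlabd-8(17)-en-12-oate
Conditions: Ph3PCH3Br, KOt-Bu, THF, 0 °C → reflux
Reagents that add atoms: methyltriphenylphosphonium bromide, C[P+](c1ccccc1)(c1ccccc1)c1ccccc1.[Br-]
Why: Wittig methylenation is the standard way to the exocyclic alkene of 8-oxo labdanes; the ester is inert to the ylide, the equatorial chloride has no antiperiplanar hydrogen for elimination, and C9 stays in its thermodynamic configuration.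

Step 9
Reactants: 12 ethyl 2α-chloro-13,14,15,16-tetranorlabd-8(17)-en-12-oate
Product: 13 ethyl 2α-chloro-7α-hydroxy-13,14,15,16-tetranorlabd-8(17)-en-12-oate (axial OH)
Conditions: SeO2 (cat.), t-BuOOH, CH2Cl2, rt
Reagents that add atoms: tert-butyl hydroperoxide, CC(C)(C)OO
Why: Selenium dioxide allylic oxidation (ene reaction, then [2,3]-sigmatropic shift) should attack the ring methylene C7 in preference to the hindered methine C9 and restore the exocyclic alkene; removal of the axial 7α-hydrogen and suprafacial oxygen delivery give the axial 7α-alcohol.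

Step 10
Reactants: 13 ethyl 2α-chloro-7α-hydroxy-13,14,15,16-tetranorlabd-8(17)-en-12-oate
Product: 14 ethyl 2α-chloro-7-oxo-13,14,15,16-tetranorlabd-8(17)-en-12-oate
Conditions: Dess–Martin periodinane, NaHCO3, CH2Cl2, 0 °C → rt
Reagents that add atoms: none
Why: Dess–Martin oxidation of the allylic alcohol under buffered conditions should give the exo-methylene ketone without moving the double bond into the ring.

Step 11
Reactants: 14 ethyl 2α-chloro-7-oxo-13,14,15,16-tetranorlabd-8(17)-en-12-oate
Product: 15 ethyl 2α-chloro-7β-hydroxy-13,14,15,16-tetranorlabd-8(17)-en-12-oate (equatorial OH)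
Conditions: NaBH4, CeCl3·7H2O, MeOH, −78 → 0 °C
Reagents that add atoms: none
Why: Luche reduction gives 1,2-reduction of the enone; the small hydride should enter axially from the α face (only 5α-H and 9α-H nearby) and set the equatorial 7β-alcohol, with ester and chloride inert.

Step 12
Reactants: 15 ethyl 2α-chloro-7β-hydroxy-13,14,15,16-tetranorlabd-8(17)-en-12-oate
Product: 16 2α-chloro-7β-hydroxy-13,14,15,16-tetranorlabd-8(17)-en-12-al
Conditions: DIBAL-H (2.2 equiv), CH2Cl2, −78 °C; Rochelle salt work-up
Reagents that add atoms: none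
Why: DIBAL-H partial reduction of the ester stops at the aluminium hemiacetal at −78 °C and releases the aldehyde on work-up; it is placed before acetylation because an acetate would not survive it.

Step 13
Reactants: 16 2α-chloro-7β-hydroxy-13,14,15,16-tetranorlabd-8(17)-en-12-al
Product: 17 7β-acetoxy-2α-chloro-13,14,15,16-tetranorlabd-8(17)-en-12-al
Conditions: Ac2O, pyridine, DMAP (cat.), CH2Cl2, 0 °C
Reagents that add atoms: acetic anhydride, CC(=O)OC(C)=O
Why: DMAP-catalysed acylation of the equatorial secondary allylic alcohol is routine and should leave the aldehyde untouched at 0 °C.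

Step 14
Reactants: 18 maleimide
Product: 19 3-(triphenyl-λ5-phosphanylidene)pyrrolidine-2,5-dione
Conditions: PPh3, acetone, reflux
Reagents that add atoms: triphenylphosphine, c1ccc(cc1)P(c1ccccc1)c1ccccc1
Why: Conjugate addition of the phosphine to maleimide and proton shift give the stabilised succinimide ylide, a known crystalline Wittig reagent.

Step 15
Reactants: 17 7β-acetoxy-2α-chloro-13,14,15,16-tetranorlabd-8(17)-en-12-al; 19 3-(triphenyl-λ5-phosphanylidene)pyrrolidine-2,5-dione
Product: 20 CNP0220384.1, (E)-7β-acetoxy-2α-chloro-labda-8(17),12-diene-15,16-dicarboximide (2S,5S,7S,9R,10S)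
Conditions: THF, 60 °C
Reagents that add atoms: none
Why: Wittig olefination with a stabilised ylide under neutral conditions should give the E-alkylidenesuccinimide (chain trans to the C16 carbonyl) and tolerate acetate, chloride, the imide N–H and the exocyclic alkene.

Compound list
1 | (S)-α-ionone, (E)-4-[(1S)-2,6,6-trimethylcyclohex-2-en-1-yl]but-3-en-2-one | CC(=O)/C=C/[C@H]1C(C)(C)CCC=C1C | starting material
2 | (S)-7,8-dihydro-α-ionone | CC(=O)CC[C@H]1C(C)(C)CCC=C1C | intermediate
3 | ethyl glyoxylate | CCOC(=O)C=O | starting material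
4 | lithium enolate of 2 (methyl side) | [Li]OC(=C)CC[C@H]1C(C)(C)CCC=C1C | intermediate (not isolated)
5 | ethyl 2-hydroxy-4-oxo-6-[(1S)-2,6,6-trimethylcyclohex-2-en-1-yl]hexanoate, both C2 epimers | CCOC(=O)C(O)CC(=O)CC[C@H]1C(C)(C)CCC=C1C | intermediate
6 | C2 methanesulfonate of 5 | CCOC(=O)C(OS(C)(=O)=O)CC(=O)CC[C@H]1C(C)(C)CCC=C1C | intermediate (not isolated)
7 | ethyl (E)-4-oxo-6-[(1S)-2,6,6-trimethylcyclohex-2-en-1-yl]hex-2-enoate | CCOC(=O)/C=C/C(=O)CC[C@H]1C(C)(C)CCC=C1C | intermediate
8 | ethyl (E)-3-{2-[2-((1S)-2,6,6-trimethylcyclohex-2-en-1-yl)ethyl]-1,3-dioxolan-2-yl}prop-2-enoate | CCOC(=O)/C=C/C1(CC[C@H]2C(C)(C)CCC=C2C)OCCO1 | intermediate (key-step precursor)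
9 | ethyl 8,8-(ethylenedioxy)-13,14,15,16,17-pentanorlabdan-12-oate (5α-H, 9α-H, 10β-CH3) | O1CCOC12CC[C@H]3C(C)(C)CCC[C@]3(C)[C@H]2CC(=O)OCC | intermediate (key-step product)
10 | ethyl 8-oxo-13,14,15,16,17-pentanorlabdan-12-oate | O=C1CC[C@H]2C(C)(C)CCC[C@]2(C)[C@H]1CC(=O)OCC | intermediate
11 | ethyl 2α-chloro-8-oxo-13,14,15,16,17-pentanorlabdan-12-oate | O=C1CC[C@H]2C(C)(C)C[C@H](Cl)C[C@]2(C)[C@H]1CC(=O)OCC | intermediate
12 | ethyl 2α-chloro-13,14,15,16-tetranorlabd-8(17)-en-12-oate | C=C1CC[C@H]2C(C)(C)C[C@H](Cl)C[C@]2(C)[C@H]1CC(=O)OCC | intermediate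
13 | ethyl 2α-chloro-7α-hydroxy-13,14,15,16-tetranorlabd-8(17)-en-12-oate | C=C1[C@H](O)C[C@H]2C(C)(C)C[C@H](Cl)C[C@]2(C)[C@H]1CC(=O)OCC | intermediate
14 | ethyl 2α-chloro-7-oxo-13,14,15,16-tetranorlabd-8(17)-en-12-oate | C=C1C(=O)C[C@H]2C(C)(C)C[C@H](Cl)C[C@]2(C)[C@H]1CC(=O)OCC | intermediate
15 | ethyl 2α-chloro-7β-hydroxy-13,14,15,16-tetranorlabd-8(17)-en-12-oate | C=C1[C@@H](O)C[C@H]2C(C)(C)C[C@H](Cl)C[C@]2(C)[C@H]1CC(=O)OCC | intermediate
16 | 2α-chloro-7β-hydroxy-13,14,15,16-tetranorlabd-8(17)-en-12-al | C=C1[C@@H](O)C[C@H]2C(C)(C)C[C@H](Cl)C[C@]2(C)[C@H]1CC=O | intermediate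
17 | 7β-acetoxy-2α-chloro-13,14,15,16-tetranorlabd-8(17)-en-12-al | C=C1[C@@H](OC(C)=O)C[C@H]2C(C)(C)C[C@H](Cl)C[C@]2(C)[C@H]1CC=O | intermediate
18 | maleimide | O=C1C=CC(=O)N1 | starting material
19 | 3-(triphenyl-λ5-phosphanylidene)pyrrolidine-2,5-dione | O=C1CC(=P(c2ccccc2)(c2ccccc2)c2ccccc2)C(=O)N1 | intermediate
20 | CNP0220384.1, (E)-7β-acetoxy-2α-chloro-labda-8(17),12-diene-15,16-dicarboximide | C=C1[C@@H](OC(C)=O)C[C@H]2C(C)(C)C[C@H](Cl)C[C@]2(C)[C@H]1C/C=C1\CC(=O)NC1=O | target

Total step count: 15. Longest linear sequence: 14 (steps 1–13 and 15; step 14 is a one-step side branch).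

Steps most likely to fail

Step 5. The tertiary radical may be reduced by a second hydrogen-atom transfer before it reaches the hindered C9. Reversible hydrogen-atom transfer may also move the ring double bond towards C5 and erode that centre, or closure may occur on the other face to the cis-fused ring. The fallback separates radical generation from the hydride. Setting out from 8, Mukaiyama hydration (Co(acac)2, PhSiH3, O2, i-PrOH) of the ring alkene should give the tertiary C10 alcohol F1 as both C10 epimers. Acylation with methyl chlorooxoacetate (Et3N, DMAP) gives the mixed methyl oxalate F2, and one equivalent of CsOH gives the caesium oxalate F3. Visible-light photoredox oxidation (Ir[dF(CF3)ppy]2(dtbbpy)PF6, blue LEDs, DME/DMF, H2O) then releases the same C10 radical by double decarboxylation with no hydride present, so the 6-exo addition to C9 has no reductive competitor. The product is 9, where the route is rejoined.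

Step 7. The amidyl radical may not discriminate well enough between the C2 methylene and the other ring methylenes, or chlorine may be delivered to both faces of the C2 radical. The fallback places the C2 oxygen by classical means before the ring closure. Setting out from 8, allylic oxidation of the ring methylene next to the alkene (CrO3·3,5-dimethylpyrazole) gives the ring enone F4, and Luche reduction gives the allylic alcohol F5 (both epimers are usable). Silylation (TBSCl, imidazole) gives the silyl ether F6, and the ring closure under the conditions of step 5 gives the bicyclic silyl ether F7. TBAF gives the alcohol F8 and Dess–Martin oxidation the 2-ketone F9. NaBH4 should add hydride from the α face, because the β face is blocked by the two syn-axial methyl groups, and give the axial 2β-alcohol F10. Appel chlorination (PPh3, CCl4) with inversion gives the equatorial 2α-chloro ketal F11, and 2 M HCl in THF removes the dioxolane to return to 11.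

Step 4. The diol may add in conjugate fashion to the doubly activated alkene, or the ring alkene may attack the activated carbonyl (Prins-type closure), instead of ketal formation. The fallback masks C8 by reduction. Setting out from 7, Luche reduction gives the γ-hydroxy enoate F12 (both C8 epimers) and TESCl/imidazole gives the silyl ether F13. The ring closure under the conditions of step 5 gives the bicyclic silyl ether F14. Jones oxidation (CrO3, H2SO4, acetone, 0 °C) then cleaves the silyl ether and oxidises C8 in one operation, returning to 10.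

Further compounds
F1 | step 5 | ethyl (E)-3-{2-[2-((1S)-2-hydroxy-2,6,6-trimethylcyclohexyl)ethyl]-1,3-dioxolan-2-yl}prop-2-enoate, both C10 epimers | CCOC(=O)/C=C/C1(CC[C@H]2C(C)(C)CCCC2(C)O)OCCO1
F2 | step 5 | methyl oxalate of the tertiary alcohol F1 | CCOC(=O)/C=C/C1(CC[C@H]2C(C)(C)CCCC2(C)OC(=O)C(=O)OC)OCCO1
F3 | step 5 | caesium oxalate of the tertiary alcohol F1 | CCOC(=O)/C=C/C1(CC[C@H]2C(C)(C)CCCC2(C)OC(=O)C(=O)[O-])OCCO1.[Cs+]
F4 | step 7 | ethyl (E)-3-{2-[2-((1S)-2,6,6-trimethyl-4-oxocyclohex-2-en-1-yl)ethyl]-1,3-dioxolan-2-yl}prop-2-enoate | CCOC(=O)/C=C/C1(CC[C@H]2C(C)(C)CC(=O)C=C2C)OCCO1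
F5 | step 7 | ring allylic alcohol from F4, both carbinol epimers | CCOC(=O)/C=C/C1(CC[C@H]2C(C)(C)CC(O)C=C2C)OCCO1
F6 | step 7 | tert-butyldimethylsilyl ether of F5 | CCOC(=O)/C=C/C1(CC[C@H]2C(C)(C)CC(O[Si](C)(C)C(C)(C)C)C=C2C)OCCO1
F7 | step 7 | 2-(tert-butyldimethylsilyloxy) derivative of 9, C2 epimers | O1CCOC12CC[C@H]3C(C)(C)CC(O[Si](C)(C)C(C)(C)C)C[C@]3(C)[C@H]2CC(=O)OCC
F8 | step 7 | 2-hydroxy derivative of 9, C2 epimers | O1CCOC12CC[C@H]3C(C)(C)CC(O)C[C@]3(C)[C@H]2CC(=O)OCC
F9 | step 7 | 2-oxo derivative of 9 | O1CCOC12CC[C@H]3C(C)(C)CC(=O)C[C@]3(C)[C@H]2CC(=O)OCC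
F10 | step 7 | 2β-hydroxy derivative of 9 (axial OH) | O1CCOC12CC[C@H]3C(C)(C)C[C@@H](O)C[C@]3(C)[C@H]2CC(=O)OCC
F11 | step 7 | 2α-chloro derivative of 9 | O1CCOC12CC[C@H]3C(C)(C)C[C@H](Cl)C[C@]3(C)[C@H]2CC(=O)OCC
F12 | step 4 | ethyl (E)-4-hydroxy-6-[(1S)-2,6,6-trimethylcyclohex-2-en-1-yl]hex-2-enoate, both C4 epimers | CCOC(=O)/C=C/C(O)CC[C@H]1C(C)(C)CCC=C1C
F13 | step 4 | triethylsilyl ether of F12 | CCOC(=O)/C=C/C(O[Si](CC)(CC)CC)CC[C@H]1C(C)(C)CCC=C1C
F14 | step 4 | ethyl 8-(triethylsilyloxy)-13,14,15,16,17-pentanorlabdan-12-oate, C8 epimers | CC[Si](CC)(CC)OC1CC[C@H]2C(C)(C)CCC[C@]2(C)[C@H]1CC(=O)OCC
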